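**Plan**
- Retrosynthesis: cut the ester C–O bond at C6; take the C6 carbinol back to the C6 ketone of a C6/C9 ene-1,4-dione, and that to a C5=C6 alkene plus a C9 alkenylsilane; then cut C9–C10 and C7–C8 together as a Rh(I) (5+2) transform.
- Enabling feature: C10 is a CH2 between the C9 carbonyl and the quaternary ring-fusion carbon C1. C1–C10 can therefore be folded with C5 into a cyclopropane; with C6=C7 as a vinyl group on C5, the carbons C7–C6–C5(–C1)–C10 are a vinylcyclopropane inside a bicyclo[3.1.0]hexane that already holds the cyclopentane ring C1–C5. C8≡C9 is a propyne whose silyl group is the masked C9 oxygen.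
- Forward order: cyclopentenol, then cyclopropane (bicyclo[3.1.0]hexane), then the C4 carbinol, then the seven-membered ring by (5+2) with C9–C10 as the closing bond, then oxidation-state adjustment and esterification.
- Stereochemistry: a CBS-derived temporary carbinol directs the Simmons–Smith step and fixes C1; C4 comes from exo epoxidation (anti to the cyclopropane CH2) and hydride opening; C5 from equilibration next to the C6 ketone; C6 from reduction directed by the C4–OH.

Key step: step 10

Remark: daucane numbering is used throughout (C1 = CH3-bearing ring-fusion carbon, C2/C3 = ring CH2, C4 = C(OH)iPr, C5 = ring-fusion CH, C6 = ester carbon, C7=C8(CH3), C9 = C=O, C10 = CH2); compounds 1, 11, 12 and 20 are assumed to be commercial.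

**Step 1**
Reactants: 1 2-bromo-3-methylcyclopent-2-en-1-one
Product: 2 (R)-2-bromo-3-methylcyclopent-2-en-1-ol
Conditions: (S)-Me-CBS (10 mol %), BH3·SMe2, THF, −20 °C
Reagents that add atoms: none
Why: Corey–Bakshi–Shibata reduction, in which the bromovinyl arm acts as the large group so that the (S)-catalyst should give the (R)-carbinol, a temporary stereocentre that later controls C1.

**Step 2**
Reactants: 2 (R)-2-bromo-3-methylcyclopent-2-en-1-ol
Product: 3 (R)-2-ethenyl-3-methylcyclopent-2-en-1-ol
Conditions: Bu3SnCH=CH2, Pd(PPh3)4 (5 mol %), toluene, 90 °C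
Reagents that add atoms: tributyl(vinyl)stannane C=C[Sn](CCCC)(CCCC)CCCC
Why: Stille coupling of an alkenyl bromide, which tolerates the free allylic alcohol and leaves the carbinol centre untouched.

**Step 3**
Reactants: 3 (R)-2-ethenyl-3-methylcyclopent-2-en-1-ol
Product: 4 (1R,2R,5R)-1-ethenyl-5-methylbicyclo[3.1.0]hexan-2-ol
Conditions: Et2Zn, CH2I2, CH2Cl2, −10 → 0 °C
Reagents that add atoms: diiodomethane ICI
Why: Hydroxyl-directed Simmons–Smith (Furukawa) cyclopropanation, in which the zinc alkoxide should deliver CH2 (the future C10) to the allylic tetrasubstituted ring alkene on the face of the OH, setting C1 (and, for the time being, C5) while the remote monosubstituted vinyl group reacts more slowly.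

**Step 4**
Reactants: 4 (1R,2R,5R)-1-ethenyl-5-methylbicyclo[3.1.0]hexan-2-ol
Product: 5 (1R,5R)-1-ethenyl-5-methylbicyclo[3.1.0]hexan-2-one
Conditions: DMP, CH2Cl2, 0 °C → rt
Reagents that add atoms: none
Why: Dess–Martin oxidation removes the temporary carbinol once it has set the cyclopropane face; no epimerisable centre is present.

**Step 5**
Reactants: 5 (1R,5R)-1-ethenyl-5-methylbicyclo[3.1.0]hexan-2-one
Product: 7 (1R,5R)-1-ethenyl-5-methylbicyclo[3.1.0]hex-2-en-2-yl trifluoromethanesulfonate, via potassium enolate 6 (not isolated)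
Conditions: KHMDS, THF, −78 °C; then PhNTf2, −78 → 0 °C
Reagents that add atoms: N-phenylbis(trifluoromethanesulfonimide) O=S(=O)(N(c1ccccc1)S(=O)(=O)C(F)(F)F)C(F)(F)F
Why: Enol triflate formation, regiochemically unambiguous because only C3 carries α-hydrogens (the other α-carbon is the quaternary cyclopropane carbon).

**Step 6**
Reactants: 7 (1R,5R)-1-ethenyl-5-methylbicyclo[3.1.0]hex-2-en-2-yl trifluoromethanesulfonate
Product: 8 (1R,5R)-1-ethenyl-5-methyl-2-(propan-2-yl)bicyclo[3.1.0]hex-2-ene
Conditions: i-PrMgCl, PdCl2(dppf) (3 mol %), THF, 0 °C → rt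
Reagents that add atoms: isopropylmagnesium chloride CC(C)[Mg]Cl
Why: Kumada–Corriu coupling with the dppf ligand, the standard system for secondary alkyl Grignard reagents because fast reductive elimination suppresses β-hydride isomerisation of the isopropyl group.

**Step 7**
Reactants: 8 (1R,5R)-1-ethenyl-5-methyl-2-(propan-2-yl)bicyclo[3.1.0]hex-2-ene
Product: 9 exo-2,3-epoxide of 8 (1-ethenyl-5-methyl-2-(propan-2-yl)-2,3-epoxybicyclo[3.1.0]hexane, oxirane oxygen anti to the cyclopropane CH2)
Conditions: mCPBA, CH2Cl2/aq. NaHCO3, −10 → 0 °C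
Reagents that add atoms: 3-chloroperoxybenzoic acid OOC(=O)c1cccc(Cl)c1
Why: Prilezhaev epoxidation should take the electron-rich trisubstituted ring alkene in preference to the vinyl group and approach from the exo face, anti to the cyclopropane methylene, which places the C4 oxygen on the β face.

**Step 8**
Reactants: 9 exo-2,3-epoxide of 8
Product: 10 (1R,2R,5R)-1-ethenyl-5-methyl-2-(propan-2-yl)bicyclo[3.1.0]hexan-2-ol
Conditions: LiAlH4, THF, 0 °C → reflux
Reagents that add atoms: none
Why: SN2 hydride opening at the secondary epoxide carbon (C3) leaves the C4–O bond untouched and so should give the tertiary alcohol with OH anti and isopropyl syn to the cyclopropane CH2 (4β-OH, 4α-iPr).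

**Step 9**
Reactants: 11 prop-1-yn-1-ylmagnesium bromide; 12 chlorotriethoxysilane
Product: 13 triethoxy(prop-1-yn-1-yl)silane
Conditions: THF, 0 °C → rt
Reagents that add atoms: none
Why: Substitution at silicon by an alkynyl Grignard reagent gives the alkyne partner, whose silyl group is both the regiocontrol element and the masked C9 oxygen.

**Step 10**
Reactants: 10 (1R,2R,5R)-1-ethenyl-5-methyl-2-(propan-2-yl)bicyclo[3.1.0]hexan-2-ol; 13 triethoxy(prop-1-yn-1-yl)silane
Product: 14 (3R,8aR)-6,8a-dimethyl-3-(propan-2-yl)-7-(triethoxysilyl)-1,2,3,5,8,8a-hexahydroazulen-3-ol (9-silyl-dauca-5,8-dien-4β-ol)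
Conditions: [Rh(CO)2Cl]2 (5 mol %), 13 (1.5 equiv), 1,2-dichloroethane, 80 °C
Reagents that add atoms: none
Why: Rh(I) binds the vinylcyclopropane of 10 and cleaves the C5–C10 cyclopropane bond to a σ-alkyl/π-allyl rhodacycle (Rh–C10H2, allyl C5–C6–C7); the alkyne inserts at the allyl terminus (C7–C8 bond) and C(sp2)–C(sp3) reductive elimination then joins C9 to C10 and closes the seven-membered ring. The closest known reaction type is the Rh(I)-catalysed intermolecular (5+2) cycloaddition of 1-substituted vinylcyclopropanes with alkynes (Wender). The cycloheptadiene closes by reductive elimination from an eight-membered rhodacycle, a formal (5+2) closure with C7, C6, C5, C1, C10 as the five-carbon unit and C8, C9 as the two-carbon unit. No stereocentre is created: C1 keeps the configuration set in step 3 because only C5–C10 is broken, C5 becomes sp2 and C4 is untouched. The step needs cleavage of C5–C10 and not C5–C1, which should follow because Rh then bears a primary CH2 instead of the quaternary C1; it needs Si on C9 and CH3 on C8, which should follow because the bulky silyl group sits distal to the forming C7–C8 bond and α to Rh during insertion; and it needs a rhodacycle that cannot lose a β-hydride, which the quaternary C1 and C4 on either side ensure.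

**Step 11**
Reactants: 14 (3R,8aR)-6,8a-dimethyl-3-(propan-2-yl)-7-(triethoxysilyl)-1,2,3,5,8,8a-hexahydroazulen-3-ol
Product: 16 (3R,8aR)-3,4-dihydroxy-6,8a-dimethyl-3-(propan-2-yl)octahydroazulen-7(1H)-one (4β,6-dihydroxydaucan-9-one; mixture of epimers at C5, C6 and C8), via C6-alkylborane 15 (not isolated)
Conditions: BH3·THF, THF, 0 °C → rt; then MeOH; KF, KHCO3, 30% H2O2, THF/MeOH, 50 °C
Reagents that add atoms: hydrogen peroxide OO
Why: Hydroboration of the trisubstituted C5=C6 alkene puts boron on C6 (the tetrasubstituted alkenylsilane is too hindered to compete), and the fluoride-assisted alkaline peroxide then oxidises both the C–B bond and the alkenyl C–Si bond (Tamao–Fleming oxidation to the enol, hence the C9 ketone); the configurations at C5, C6 and C8 are left open because step 12 erases or equilibrates all three.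

**Step 12**
Reactants: 16 (3R,8aR)-3,4-dihydroxy-6,8a-dimethyl-3-(propan-2-yl)octahydroazulen-7(1H)-one
Product: 18 (3R,3aR,8aR)-3-hydroxy-6,8a-dimethyl-3-(propan-2-yl)-1,2,3,3a,8,8a-hexahydroazulene-4,7-dione (4β-hydroxydauc-7-ene-6,9-dione), via saturated 6,9-diketone 17 (not isolated)
Conditions: IBX (4 equiv), DMSO, rt then 65 °C
Reagents that add atoms: none
Why: IBX oxidises the C6 alcohol and then dehydrogenates the 1,4-diketone at C7–C8, the only position with the required α/β hydrogen pair, while C5–H, now α to the C6 ketone, should equilibrate to the trans ring fusion in which C6 is anti to the isopropyl group and hydrogen-bonded to the C4–OH.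

**Step 13**
Reactants: 18 (3R,3aR,8aR)-3-hydroxy-6,8a-dimethyl-3-(propan-2-yl)-1,2,3,3a,8,8a-hexahydroazulene-4,7-dione
Product: 19 lancerodiol, (3R,3aS,4S,8aR)-3,4-dihydroxy-6,8a-dimethyl-3-(propan-2-yl)-1,2,3,3a,4,8a-hexahydroazulen-7(8H)-one
Conditions: Me4NBH(OAc)3, MeCN/AcOH (1:1), −30 → −10 °C
Reagents that add atoms: none
Why: Evans–Saksena reduction, in which ligand exchange at the C4–OH and intramolecular hydride delivery to the β face of the C6 carbonyl should give the anti-1,3-diol (6α-OH), while the C9 ketone has no directing hydroxyl and is not reduced by triacetoxyborohydride.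

**Step 14**
Reactants: 19 lancerodiol; 20 4-[(tert-butyldimethylsilyl)oxy]benzoic acid
Product: 21 lancerodiol 4-[(tert-butyldimethylsilyl)oxy]benzoate (ester at C6)
Conditions: DCC, DMAP (cat.), CH2Cl2, 0 °C → rt
Reagents that add atoms: none
Why: Steglich esterification acylates the secondary C6 alcohol, the hindered tertiary C4 alcohol being inert under these conditions.

**Step 15**
Reactants: 21 lancerodiol 4-[(tert-butyldimethylsilyl)oxy]benzoate
Product: 22 lancerodiol p-hydroxybenzoate, [(3R,3aS,4S,8aR)-3-hydroxy-6,8a-dimethyl-7-oxo-3-(propan-2-yl)-1,2,3,3a,4,7,8,8a-octahydroazulen-4-yl] 4-hydroxybenzoate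
Conditions: HF·pyridine, THF/pyridine, 0 °C
Reagents that add atoms: none
Why: Fluoride cleavage of the aryl silyl ether under mildly acidic, non-basic conditions leaves the benzoate, the tertiary alcohol and the γ-acyloxy enone untouched.

**Compound list**
1 | 2-bromo-3-methylcyclopent-2-en-1-one | CC1=C(Br)C(=O)CC1 | starting material
2 | (R)-2-bromo-3-methylcyclopent-2-en-1-ol | O[C@H]1C(Br)=C(C)CC1 | intermediate
3 | (R)-2-ethenyl-3-methylcyclopent-2-en-1-ol | O[C@H]1C(C=C)=C(C)CC1 | intermediate
4 | (1R,2R,5R)-1-ethenyl-5-methylbicyclo[3.1.0]hexan-2-ol (OH cis to the cyclopropane CH2) | O[C@@H]1CC[C@]2(C)C[C@]12C=C | intermediate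
5 | (1R,5R)-1-ethenyl-5-methylbicyclo[3.1.0]hexan-2-one | O=C1CC[C@]2(C)C[C@]12C=C | intermediate
6 | potassium enolate of 5 | [K+].[O-]C1=CC[C@]2(C)C[C@]12C=C | intermediate (not isolated)
7 | (1R,5R)-1-ethenyl-5-methylbicyclo[3.1.0]hex-2-en-2-yl trifluoromethanesulfonate | O=S(=O)(OC1=CC[C@]2(C)C[C@]12C=C)C(F)(F)F | intermediate
8 | (1R,5R)-1-ethenyl-5-methyl-2-(propan-2-yl)bicyclo[3.1.0]hex-2-ene | CC(C)C1=CC[C@]2(C)C[C@]12C=C | intermediate
9 | exo-2,3-epoxide of 8 (oxirane O anti to the cyclopropane CH2) | CC(C)[C@]12O[C@H]1C[C@]1(C)C[C@]21C=C | intermediate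
10 | (1R,2R,5R)-1-ethenyl-5-methyl-2-(propan-2-yl)bicyclo[3.1.0]hexan-2-ol (OH anti to the cyclopropane CH2) | CC(C)[C@]1(O)CC[C@]2(C)C[C@]12C=C | intermediate
11 | prop-1-yn-1-ylmagnesium bromide | CC#C[Mg]Br | starting material
12 | chlorotriethoxysilane | CCO[Si](Cl)(OCC)OCC | starting material
13 | triethoxy(prop-1-yn-1-yl)silane | CC#C[Si](OCC)(OCC)OCC | intermediate
14 | (3R,8aR)-6,8a-dimethyl-3-(propan-2-yl)-7-(triethoxysilyl)-1,2,3,5,8,8a-hexahydroazulen-3-ol | CC1=C([Si](OCC)(OCC)OCC)C[C@@]2(C)CC[C@@](O)(C(C)C)C2=CC1 | intermediate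
15 | C6-alkylborane from 14 (drawn as the RBH2 monomer; C5/C6 epimers) | CC1=C([Si](OCC)(OCC)OCC)C[C@@]2(C)CC[C@@](O)(C(C)C)C2C(B)C1 | intermediate (not isolated)
16 | (3R,8aR)-3,4-dihydroxy-6,8a-dimethyl-3-(propan-2-yl)octahydroazulen-7(1H)-one (epimers at C5, C6, C8) | CC1CC(O)C2[C@](C)(CC[C@@]2(O)C(C)C)CC1=O | intermediate
17 | (3R,8aR)-3-hydroxy-6,8a-dimethyl-3-(propan-2-yl)octahydroazulene-4,7-dione (epimers at C5, C8) | CC1CC(=O)C2[C@](C)(CC[C@@]2(O)C(C)C)CC1=O | intermediate (not isolated)
18 | (3R,3aR,8aR)-3-hydroxy-6,8a-dimethyl-3-(propan-2-yl)-1,2,3,3a,8,8a-hexahydroazulene-4,7-dione | CC1=CC(=O)[C@@H]2[C@](C)(CC[C@@]2(O)C(C)C)CC1=O | intermediate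
19 | lancerodiol, (3R,3aS,4S,8aR)-3,4-dihydroxy-6,8a-dimethyl-3-(propan-2-yl)-1,2,3,3a,4,8a-hexahydroazulen-7(8H)-one | CC1=C[C@H](O)[C@@H]2[C@](C)(CC[C@@]2(O)C(C)C)CC1=O | intermediate
20 | 4-[(tert-butyldimethylsilyl)oxy]benzoic acid | CC(C)(C)[Si](C)(C)Oc1ccc(cc1)C(=O)O | starting material
21 | lancerodiol 4-[(tert-butyldimethylsilyl)oxy]benzoate | CC1=C[C@H](OC(=O)c2ccc(O[Si](C)(C)C(C)(C)C)cc2)[C@@H]2[C@](C)(CC[C@@]2(O)C(C)C)CC1=O | intermediate
22 | lancerodiol p-hydroxybenzoate | CC1=C[C@H](OC(=O)c2ccc(O)cc2)[C@@H]2[C@](C)(CC[C@@]2(O)C(C)C)CC1=O | target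

**Step count and risks**
Total step count: 15. Longest linear sequence: 14 (steps 1–8 and 10–15; step 9 is a side branch).

Steps most likely to fail:

1. Step 10. Alkyne insertion and the final reductive elimination at the neopentyl C10 may be slow enough for alkyne oligomerisation or unproductive Rh-induced opening of the cyclopropane to take over. Insertion regiocontrol may erode, and Si–OEt groups may exchange with the free tertiary alcohol. The fallback drops the alkoxysilane and uses the trialkylsilane/epoxysilane tactic for the C9 carbonyl. It sets out from 10: the same Rh catalysis with commercial 1-(trimethylsilyl)propyne should give the 9-trimethylsilyl cycloadduct F1. Hydroboration and oxidation (BH3·THF; NaOH, H2O2) then gives the C6 alcohol with the vinylsilane intact, diol F2. mCPBA converts this into the α,β-epoxysilane F3, and dilute H2SO4 in aqueous THF opens it at the silicon-bearing carbon; loss of trimethylsilanol then delivers hydroxy ketone 16, where the route is rejoined.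

2. Step 12. Under warm, acidic IBX conditions the β-hydroxy ketone (C4–OH/C6=O) may dehydrate or undergo retro-aldol opening of the five-membered ring, and equilibration at C5 may be incomplete. The fallback postpones the dehydrogenation until the C6 ketone no longer exists. It sets out from 16: DMP at room temperature gives diketone 17, which is isolated and equilibrated at C5 with a trace of DBU. Directed reduction of 17 with Me4NBH(OAc)3 gives the saturated 6α-hydroxy-9-ketone F4. DCC/DMAP coupling with 20 gives its 4-silyloxybenzoate F5. IBX in DMSO at 70 °C then introduces the C7=C8 double bond and gives 21, where the route is rejoined.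

3. Step 13. Ligand exchange at the hindered tertiary C4–OH may be slow, so that hydride is delivered without direction and with poor site or facial selectivity. The fallback uses external hydride on a chelate, followed by inversion. It sets out from 18: NaBH4/CeCl3·7H2O in MeOH at −78 °C should reduce the Ce-chelated C6 carbonyl from the α face, away from the angular methyl and the metal-bridged C4–O. This gives the syn-diol, 6-epi-lancerodiol F6 (6β-OH). Mitsunobu esterification of F6 with 20 (PPh3, DIAD, THF) inverts C6 and gives 21, where the route is rejoined.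

**Further compounds**
F1 | step 10 | (3R,8aR)-6,8a-dimethyl-3-(propan-2-yl)-7-(trimethylsilyl)-1,2,3,5,8,8a-hexahydroazulen-3-ol | CC1=C([Si](C)(C)C)C[C@@]2(C)CC[C@@](O)(C(C)C)C2=CC1
F2 | step 10 | 9-(trimethylsilyl)dauc-8-ene-4β,6-diol (C5/C6 epimers) | CC1=C([Si](C)(C)C)C[C@@]2(C)CC[C@@](O)(C(C)C)C2C(O)C1
F3 | step 10 | 8,9-epoxy-9-(trimethylsilyl)daucane-4β,6-diol (epoxysilane of F2) | CC12OC1([Si](C)(C)C)C[C@@]1(C)CC[C@@](O)(C(C)C)C1C(O)C2
F4 | step 12 | (3R,3aS,4S,8aR)-3,4-dihydroxy-6,8a-dimethyl-3-(propan-2-yl)octahydroazulen-7(1H)-one (C8 epimers) | CC1C[C@H](O)[C@@H]2[C@](C)(CC[C@@]2(O)C(C)C)CC1=O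
F5 | step 12 | 4-[(tert-butyldimethylsilyl)oxy]benzoate of F4 | CC1C[C@H](OC(=O)c2ccc(O[Si](C)(C)C(C)(C)C)cc2)[C@@H]2[C@](C)(CC[C@@]2(O)C(C)C)CC1=O
F6 | step 13 | 6-epi-lancerodiol (6β-OH) | CC1=C[C@@H](O)[C@@H]2[C@](C)(CC[C@@]2(O)C(C)C)CC1=O
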